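(The readings were computed from invented constants; scatter was added.)

We read a ratio first. A single-handed catalyst turns two mirror-image substrates into two products, and each product step also uses a partner that dissolves from a solid reagent.

all flasks: left-handed substrate 11 mM; right-handed substrate 11 mM; free catalyst 1.4 mM; added ligand 5.9 mM; impurity 0.19 mM

|  | solid reagent | remark | time |
|---|---|---|---|
| spring | 8.4 mM | run made earlier |  |
| autumn | 18 mM | run made earlier |  |
| Monday's | 13.2 mM |  | 10 d |
| Sunday's | 25.0 mM |  | 10 d |

- spring (time / d: left-handed product / %, right-handed product / %): 2.08: 0.9, 0; 4.00: 3.0, 1.3; 6.00: 4.1, 2.4; 8.00: 6.6, 2.6; 10.0: 7.4, 4.1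
- autumn (time / d: left-handed product / %, right-handed product / %): 0.833: 0, 0.1; 1.67: 0.8, 1.2; 3.00: 2.2, 0.4; 5.00: 4.0, 1.5; 10.0: 8.0, 4.9

(scatter of a reading: 0.5 percentage points)

- which one finishes higher in excess of left-handed product over right-handed product in the product ("neither" within 2 percentage points) (Monday's / Sunday's / neither)
- excess of left-handed product over right-handed product in the product at the end, Monday's
- excess of left-handed product over right-handed product in the product at the end, Sunday's

- free catalyst is single-handed; left-handed substrate and right-handed substrate are mirror images of each other, charged as a racemate, each of them at the stated concentration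
- given per volume of solution although it is solid: solid reagent
- steps thought possible: free catalyst + added ligand <-> idle complex; solid reagent <-> partner; partner + free catalyst + left-handed substrate -> free catalyst + left-handed product; free catalyst + impurity -> spent catalyst; partner + free catalyst + right-handed substrate -> free catalyst + right-handed product
- at the start none of the solid reagent is in solution
- an excess is below zero if the other one leads

Autumn charged twice spring's solid reagent, and its last readings lie within 0.8 percentage points of spring's, so we pool the two runs. Our quantity is the product excess: left-handed product minus right-handed product, over their sum.

excess = ([left-handed product] − [right-handed product]) / ([left-handed product] + [right-handed product]) = 26.2%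

This is a reading, with a scatter of 0.5 points on each value behind it. Both product steps use the same free catalyst and partner, so those cancel in the ratio of the two rates.

Next we set the times in order. On average the runs reacted 12.2% of the substrates by the last reading, which is 0.268 mM d⁻¹.

The flask stands for: 10 d
Monday's solid reagent lasts, at that rate: 49.2 d
Sunday's solid reagent lasts, at that rate: 93.1 d
The substrates last, at that rate: 82.0 d

So we expect solid to remain in both flasks at the end. The excess has two ends. Early, it shows the ratio of the two rates, the selectivity factor. With both substrates consumed, equal charges give equal products and an excess of zero. We stop near the early end, so we expect about 26.2% in both flasks.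

The forecast says neither, with 3.2% for Monday's and 3.2% for Sunday's: “Both new runs should reach about 3.2 points”. We share its choice but not its number. Its figure is left minus right in points of the charge, while ours divides by the product.

The flasks give 26.8% for Monday's and 26.8% for Sunday's, so neither. At 10.0 d, Monday's holds 7.73% left-handed product and 4.46% right-handed product, and Sunday's holds 7.73% and 4.46%. Our excess times the 12.2% reacted in Monday's gives 3.2 points, the size of the forecast's figure.

    free catalyst + added ligand ⇌ idle complex (K = 970 L mol⁻¹, k = 150 L mol⁻¹ h⁻¹)
    solid reagent ⇌ partner, rate k2*(cs2 - [partner]) while solid is left; crystals form when [partner] > cs2 (solubility = 1.90 mM, k = 0.00740 h⁻¹)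
    partner + free catalyst + left-handed substrate → free catalyst + left-handed product (k = 14000 L² mol⁻² h⁻¹)
    free catalyst + impurity → spent catalyst (k = 12000 L mol⁻¹ h⁻¹)
    partner + free catalyst + right-handed substrate → free catalyst + right-handed product (k = 7800 L² mol⁻² h⁻¹)

Take a flask like Monday's with 15 mM of added ligand. The product steps are unchanged, so we carry 26.2%. It gives 27.2%, with left-handed product down to 5.89% at 10.0 d.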